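**Plan**

- The retrosynthesis cuts three bonds of the phenol ring (ring B: C1 OH, C2 aryloxy, C3 methyl, C4 methoxy, C5 H, C6 isopropyl): C3–C4, C1–C2 and C1–C6. The para relationship of the C1 hydroxyl and the C4 methoxy on ring B is the pattern that a methoxy(alkenyl)carbene of zerovalent chromium, an alkyne and one CO assemble, so ring B falls apart into these three pieces.
- The alkyne piece is an aryl propynyl ether. It is cut at C(sp)–CH3 and at O–C(sp) back to 4-methoxythymol, trichloroethylene and MeI; 4-methoxythymol comes from thymol by para bromination and copper-catalysed methoxylation.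
- The carbene piece is cut at its C=C bond (aldol addition, dehydration) to the methyl(methoxy)carbene complex and isobutyraldehyde, and further to Cr(CO)6, MeLi and Me3OBF4.
- Forward: ring A is bought with thymol, the two fragments are made in parallel (four and three steps), and ring B is closed last in a single step that also joins the two halves. Chromium is removed in the work-up, so nothing follows the ring closure.
- Stereochemistry: the target has no stereocentre. The (E)-dichlorovinyl ether, the (E)-alkene of the carbene complex and the racemic carbinol of the aldol adduct are all consumed on the way.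

Key step: step 8

Remark: the chromium tricarbonyl complex 17 is written in SMILES as the arene and a Cr(CO)3 fragment side by side, the chromium being bound to the face of the newly formed phenol ring.

**Route**

Step 1
Reactants: 1 thymol (2-isopropyl-5-methylphenol)
Product: 2 4-bromothymol (4-bromo-2-isopropyl-5-methylphenol)
Conditions: NBS (1.0 equiv), MeCN, 0 °C to rt
Reagents that add atoms: N-bromosuccinimide, O=C1CCC(=O)N1Br
Why: Electrophilic aromatic bromination should go to the position para to the hydroxyl, the most activated site and one not flanked by the isopropyl group.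

Step 2
Reactants: 2 4-bromothymol
Product: 3 4-methoxythymol (2-isopropyl-4-methoxy-5-methylphenol)
Conditions: NaOMe (5 equiv), CuBr (0.2 equiv), MeOH–DMF, 110 °C
Reagents that add atoms: sodium methoxide, C[O-].[Na+]
Why: Ullmann-type copper-catalysed methoxylation of an aryl bromide is well known for bromophenols, which react as their phenoxides without protection.

Step 3
Reactants: 3 4-methoxythymol; 4 trichloroethylene
Product: 5 1-{[(E)-1,2-dichloroethenyl]oxy}-2-isopropyl-4-methoxy-5-methylbenzene
Conditions: K2CO3, DMF, 70 °C
Reagents that add atoms: none
Why: Base-induced formation of dichloroacetylene from trichloroethylene and anti addition of the phenoxide across it is the standard vinylation that gives aryl (E)-1,2-dichlorovinyl ethers.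

Step 4
Reactants: 5 1-{[(E)-1,2-dichloroethenyl]oxy}-2-isopropyl-4-methoxy-5-methylbenzene
Product: 8 1-isopropyl-4-methoxy-5-methyl-2-(prop-1-yn-1-yloxy)benzene, via chloroethynyl aryl ether 6 (not isolated), via lithium aryloxyacetylide 7 (not isolated)
Conditions: n-BuLi (2.3 equiv), THF, −78 to −40 °C; then MeI, HMPA, −78 °C to rt
Reagents that add atoms: iodomethane, CI
Why: Dehydrochlorination and chlorine–lithium exchange turn the dichlorovinyl ether into the lithium aryloxyacetylide, which is C-methylated by MeI in HMPA (the dichlorovinyl ether route to ynol ethers by acetylide alkylation).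

Step 5
Reactants: 9 chromium hexacarbonyl
Product: 11 pentacarbonyl(1-methoxyethylidene)chromium, via lithium acetylchromate 10 (not isolated)
Conditions: MeLi, Et2O, 0 °C to rt; then Me3OBF4, CH2Cl2, 0 °C
Reagents that add atoms: methyllithium, [Li]C; trimethyloxonium tetrafluoroborate, C[O+](C)C.F[B-](F)(F)F
Why: Fischer-type carbene complex synthesis, in which MeLi adds to a CO ligand and the acylmetalate is methylated on oxygen by the oxonium salt.

Step 6
Reactants: 11 pentacarbonyl(1-methoxyethylidene)chromium; 12 isobutyraldehyde
Product: 14 racemic pentacarbonyl(3-hydroxy-1-methoxy-4-methylpentylidene)chromium, via lithiated carbene complex 13 (not isolated)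
Conditions: n-BuLi, THF, −78 °C; then 12 premixed with BF3·OEt2, −78 °C; H2O quench
Reagents that add atoms: none
Why: Aldol addition of the stabilised α-anion of an alkoxycarbene complex to a Lewis-acid-activated aldehyde is a known reaction; the new carbinol centre forms as a racemate and is removed in step 7.

Step 7
Reactants: 14 racemic pentacarbonyl(3-hydroxy-1-methoxy-4-methylpentylidene)chromium
Product: 16 pentacarbonyl[(E)-1-methoxy-4-methylpent-2-en-1-ylidene]chromium, via mesylate 15 (not isolated)
Conditions: MsCl, Et3N (excess), CH2Cl2, 0 °C to rt
Reagents that add atoms: none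
Why: Mesylation followed by E1cB elimination through the acidic CH2 next to the carbene carbon should give the conjugated complex with the isopropyl group trans to the carbene carbon, the less strained (E)-alkene.

Step 8
Reactants: 16 pentacarbonyl[(E)-1-methoxy-4-methylpent-2-en-1-ylidene]chromium; 8 1-isopropyl-4-methoxy-5-methyl-2-(prop-1-yn-1-yloxy)benzene
Product: 18 2-(2-isopropyl-4-methoxy-5-methylphenoxy)-6-isopropyl-4-methoxy-3-methylphenol (target), via chromium tricarbonyl arene complex 17 (not isolated)
Conditions: 16 (1.2 equiv), slow addition of 8, degassed THF (0.05 M), 50 °C; then air, Et2O, rt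
Reagents that add atoms: none
Why: Thermal loss of one CO from 16 opens a site for the ynol ether, whose methyl-bearing carbon bonds to the carbene carbon (C3–C4) to give a vinylcarbene; CO insertion (C1–C2) gives a chromium-bound dienylketene, and closure of the ketene carbon onto the isopropyl-bearing alkene carbon (C1–C6) followed by tautomerisation gives the phenol as its Cr(CO)3 complex 17, which air strips to 18. The closest known reaction type is the Dötz benzannulation of alkenyl(alkoxy)carbene complexes of zerovalent chromium with internal alkynes, heteroatom-substituted alkynes included. Ring B is closed by a 6π-electrocyclisation of the metal-bound dienylketene, the overall assembly being a [3+2+1] union of three carbons of the carbene ligand, the two alkyne carbons and one carbonyl carbon. No stereocentre is formed. The step needs regiocontrol in the alkyne insertion and benzannulation in preference to four-membered-ring closure of the ketene: the ynol ether is nucleophilic at the carbon remote from oxygen, which pairs that carbon with the electrophilic carbene carbon and so places the methyl next to the methoxy and the aryloxy next to the hydroxyl, while an alkenyl complex in THF at moderate temperature is the combination that most reliably goes on to the phenol. The carbene methoxy becomes the C4 methoxy and the inserted CO becomes the free C1 hydroxyl, so no protecting group is carried.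

**Compound list**

1 | thymol (2-isopropyl-5-methylphenol) | CC(C)c1ccc(C)cc1O | starting material
2 | 4-bromothymol (4-bromo-2-isopropyl-5-methylphenol) | CC(C)c1cc(Br)c(C)cc1O | intermediate
3 | 4-methoxythymol (2-isopropyl-4-methoxy-5-methylphenol) | COc1cc(C(C)C)c(O)cc1C | intermediate
4 | trichloroethylene | ClC=C(Cl)Cl | starting material
5 | 1-{[(E)-1,2-dichloroethenyl]oxy}-2-isopropyl-4-methoxy-5-methylbenzene | Cl/C=C(/Cl)Oc1cc(C)c(OC)cc1C(C)C | intermediate
6 | 1-[(chloroethynyl)oxy]-2-isopropyl-4-methoxy-5-methylbenzene (not isolated) | ClC#COc1cc(C)c(OC)cc1C(C)C | intermediate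
7 | lithium (2-isopropyl-4-methoxy-5-methylphenoxy)acetylide (not isolated) | [Li]C#COc1cc(C)c(OC)cc1C(C)C | intermediate
8 | 1-isopropyl-4-methoxy-5-methyl-2-(prop-1-yn-1-yloxy)benzene | CC#COc1cc(C)c(OC)cc1C(C)C | intermediate
9 | chromium hexacarbonyl | O=C=[Cr](=C=O)(=C=O)(=C=O)(=C=O)=C=O | starting material
10 | lithium pentacarbonyl(acetyl)chromate, drawn as the lithium oxycarbene (not isolated) | [Li]OC(C)=[Cr](=C=O)(=C=O)(=C=O)(=C=O)=C=O | intermediate
11 | pentacarbonyl(1-methoxyethylidene)chromium | COC(C)=[Cr](=C=O)(=C=O)(=C=O)(=C=O)=C=O | intermediate
12 | isobutyraldehyde | CC(C)C=O | starting material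
13 | pentacarbonyl(2-lithio-1-methoxyethylidene)chromium (not isolated) | [Li]CC(OC)=[Cr](=C=O)(=C=O)(=C=O)(=C=O)=C=O | intermediate
14 | racemic pentacarbonyl(3-hydroxy-1-methoxy-4-methylpentylidene)chromium | COC(CC(O)C(C)C)=[Cr](=C=O)(=C=O)(=C=O)(=C=O)=C=O | intermediate
15 | racemic pentacarbonyl[1-methoxy-4-methyl-3-(methylsulfonyloxy)pentylidene]chromium (not isolated) | COC(CC(OS(C)(=O)=O)C(C)C)=[Cr](=C=O)(=C=O)(=C=O)(=C=O)=C=O | intermediate
16 | pentacarbonyl[(E)-1-methoxy-4-methylpent-2-en-1-ylidene]chromium | COC(/C=C/C(C)C)=[Cr](=C=O)(=C=O)(=C=O)(=C=O)=C=O | intermediate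
17 | tricarbonyl[η6-2-(2-isopropyl-4-methoxy-5-methylphenoxy)-6-isopropyl-4-methoxy-3-methylphenol]chromium, metal on the phenol ring (not isolated) | COc1cc(C(C)C)c(Oc2c(C)c(OC)cc(C(C)C)c2O)cc1C.[Cr](=C=O)(=C=O)=C=O | intermediate
18 | 2-(2-isopropyl-4-methoxy-5-methylphenoxy)-6-isopropyl-4-methoxy-3-methylphenol (CNP0271085.0) | COc1cc(C(C)C)c(Oc2c(C)c(OC)cc(C(C)C)c2O)cc1C | target

**Count and risks**

Total steps: 8. Longest linear sequence: 5 steps (steps 1, 2, 3, 4 and 8, from thymol); the carbene branch has 3 steps (5, 6, 7) before the union.

Steps most likely to fail: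

Step 8. The chromium-bound ketene may close to a four-membered ring instead of the phenol, the electron-rich ynol ether may be consumed by ketene cycloaddition or oligomerisation, or the insertion may proceed with the opposite orientation. The fallback abandons the benzannulation and forms the diaryl ether bond directly, setting out from 3 and returning at 18. Bromination of 3 ortho to the hydroxyl (NBS, catalytic i-Pr2NH, CH2Cl2, 0 °C; the para position is blocked) should give 2-bromo-6-isopropyl-4-methoxy-3-methylphenol F1. Benzylation (BnBr, K2CO3, DMF) should give 2-(benzyloxy)-3-bromo-1-isopropyl-5-methoxy-4-methylbenzene F2. Ullmann diaryl ether coupling of F2 with a second portion of 3 (CuI, picolinic acid, K3PO4, DMSO, 100 °C) should give the O-benzyl ether of the target F3. Hydrogenolysis (H2, Pd/C, EtOAc) then releases 18.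

Step 4. The lithium aryloxyacetylide is a weak carbon nucleophile, so methylation may stall, and the ynol ether may hydrate during isolation. The fallback builds the propynyl ether by copper catalysis, setting out from 3 and returning at 8. Coupling of 3 with 1,1-dibromoprop-1-ene (CuI, 2,2'-bipyridine, K3PO4, toluene, 110 °C) should give 1-{[(Z)-1-bromoprop-1-en-1-yl]oxy}-2-isopropyl-4-methoxy-5-methylbenzene F4. Anti dehydrobromination with KOt-Bu in dioxane at rt should then give 8 without an acetylide alkylation.

Step 6. The stabilised carbene anion may add too slowly, and the enolisable aldehyde may be lost to self-condensation under Lewis acid. The fallback installs the alkenyl group as an organolithium, setting out from 9 and returning at 16, so that steps 5 to 7 are replaced. Hydrozirconation of 3-methylbut-1-yne with Cp2Zr(H)Cl and iodinolysis should give (E)-1-iodo-3-methylbut-1-ene F5. Iodine–lithium exchange (t-BuLi, 2 equiv, Et2O, −78 °C) should give (E)-3-methylbut-1-enyllithium F6. Addition of F6 to 9 should give the lithium alkenoylchromate F7, and methylation on oxygen with Me3OBF4 should give 16 with the alkene geometry fixed from the start.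

**Further compounds**

F1 | step 8 | 2-bromo-6-isopropyl-4-methoxy-3-methylphenol | COc1cc(C(C)C)c(O)c(Br)c1C
F2 | step 8 | 2-(benzyloxy)-3-bromo-1-isopropyl-5-methoxy-4-methylbenzene | COc1cc(C(C)C)c(OCc2ccccc2)c(Br)c1C
F3 | step 8 | 2-(benzyloxy)-1-isopropyl-3-(2-isopropyl-4-methoxy-5-methylphenoxy)-5-methoxy-4-methylbenzene (O-benzyl ether of the target) | COc1cc(C(C)C)c(Oc2c(C)c(OC)cc(C(C)C)c2OCc2ccccc2)cc1C
F4 | step 4 | 1-{[(Z)-1-bromoprop-1-en-1-yl]oxy}-2-isopropyl-4-methoxy-5-methylbenzene | C/C=C(\Br)Oc1cc(C)c(OC)cc1C(C)C
F5 | step 6 | (E)-1-iodo-3-methylbut-1-ene | CC(C)/C=C/I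
F6 | step 6 | (E)-3-methylbut-1-enyllithium | CC(C)/C=C/[Li]
F7 | step 6 | lithium pentacarbonyl[(E)-4-methylpent-2-enoyl]chromate, drawn as the lithium oxycarbene | [Li]OC(/C=C/C(C)C)=[Cr](=C=O)(=C=O)(=C=O)(=C=O)=C=O
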